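## Retrosynthetic overview

- The acid is freed last from its methyl ester. Before that, quinone ring B of the 5-hydroxy-7-methyl-1,4-naphthoquinone is cut at both aryl–carbonyl bonds (C1–C8a and C4–C4a).
- Ring A then becomes a 3-oxy-5-methylbenzyne. The unit O=C1–C2(chromonyl)=C3H–C4=O becomes a 2-silyloxyfuran, the dienol ether of a 4-aryl butenolide: the furan ring oxygen ends up on C1 and the lactone carbonyl oxygen on C4.
- Enabling feature: the phenol oxygen on C5 of ring A and the carbonyl oxygen on C4 of ring B are peri, three atoms apart (O–C5–C4a–C4–O). One iPr2Si atom can therefore bridge the aryne precursor and the furan as a temporary O–Si–O tether that fixes the regiochemistry and is lost on work-up.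
- The silaketal comes from an o-iodoaryl triflate (orcinol: iodination, mono-triflation) and a chromonyl butenolide (Suzuki–Miyaura coupling of a chromone 8-boronate with 4-bromofuran-2(5H)-one).
- Order of ring formation: chromone benzene ring bought (3,5-dimethoxytoluene), then chromone pyranone ring (enaminone cyclisation), then the temporary furan, then quinone ring B by intramolecular aryne–furan Diels–Alder reaction, hemiketal collapse and air oxidation.

Key step: step 12

Remark: the target has no stereocentre and its quinone–chromone axis is not specified, so no stereocontrol is planned; the bridgehead stereocentres of cycloadduct 20 are transient and racemic.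

## Route

Step 1
Reactants: 1 1,3-dimethoxy-5-methylbenzene
Product: 3 1-(2,6-dimethoxy-4-methylphenyl)ethan-1-one, via (2,6-dimethoxy-4-methylphenyl)lithium 2 (not isolated)
Conditions: n-BuLi, TMEDA, THF, 0 °C → rt; then MeC(O)N(OMe)Me, −78 °C → rt; aq. HCl
Reagents that add atoms: N-methoxy-N-methylacetamide, CC(=O)N(C)OC
Why: Directed ortho-lithiation takes place at the position between the two methoxy groups, and the aryllithium should be acylated only once because the Weinreb amide gives a stable chelated tetrahedral intermediate.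

Step 2
Reactants: 3 1-(2,6-dimethoxy-4-methylphenyl)ethan-1-one
Product: 4 1-(2,6-dihydroxy-4-methylphenyl)ethan-1-one
Conditions: BBr3, CH2Cl2, −78 °C → rt; H2O
Reagents that add atoms: none
Why: BBr3 ether cleavage is assisted by the ortho ketone for both methoxy groups, and the symmetry of the substrate leaves no selectivity question.

Step 3
Reactants: 4 1-(2,6-dihydroxy-4-methylphenyl)ethan-1-one
Product: 5 2-acetyl-3-hydroxy-5-methylphenyl trifluoromethanesulfonate
Conditions: Tf2O (1.05 equiv), pyridine, CH2Cl2, −20 → 0 °C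
Reagents that add atoms: trifluoromethanesulfonic anhydride, O=S(=O)(OS(=O)(=O)C(F)(F)F)C(F)(F)F
Why: O-sulfonylation of a symmetric bis-phenol gives one product whichever hydroxyl reacts, and the remaining hydroxyl is deactivated by chelation to the ketone and by the new electron-withdrawing triflate, which should stop the reaction at the mono-triflate.

Step 4
Reactants: 5 2-acetyl-3-hydroxy-5-methylphenyl trifluoromethanesulfonate
Product: 6 methyl 2-acetyl-3-hydroxy-5-methylbenzoate
Conditions: Pd(OAc)2 (cat.), dppp, CO (1 atm), MeOH, Et3N, DMF, 70 °C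
Reagents that add atoms: carbon monoxide, [C-]#[O+]; methanol, CO
Why: Palladium-catalysed methoxycarbonylation of an aryl triflate (oxidative addition to zerovalent palladium, CO insertion, methanolysis) is standard, and the chelated phenol and the ketone should be spectators in excess methanol.

Step 5
Reactants: 6 methyl 2-acetyl-3-hydroxy-5-methylbenzoate
Product: 7 methyl 2-acetyl-3-hydroxy-4-iodo-5-methylbenzoate
Conditions: NIS, TFA (cat.), MeCN, 0 °C → rt
Reagents that add atoms: N-iodosuccinimide, O=C1CCC(=O)N1I
Why: In this electrophilic aromatic iodination the position ortho to the phenol is flanked only by OH and CH3, whereas the para position is wedged between CH3 and the twisted CO2CH3 group, so the bulky iodine electrophile should prefer the ortho position.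

Step 6
Reactants: 7 methyl 2-acetyl-3-hydroxy-4-iodo-5-methylbenzoate
Product: 9 methyl 8-iodo-7-methyl-4-oxo-4H-chromene-5-carboxylate, via enaminone 8 (not isolated)
Conditions: DMF-DMA, toluene, 100 °C; then aq. HCl, CH2Cl2, rt
Reagents that add atoms: N,N-dimethylformamide dimethyl acetal, COC(OC)N(C)C
Why: Enaminone formation at the methyl ketone followed by acid-mediated intramolecular oxa-Michael addition and loss of dimethylamine is the standard chromone synthesis, and the only free phenol is the iodine-flanked one, so the ring can close in one sense only.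

Step 7
Reactants: 9 methyl 8-iodo-7-methyl-4-oxo-4H-chromene-5-carboxylate
Product: 10 methyl 7-methyl-4-oxo-8-(4,4,5,5-tetramethyl-1,3,2-dioxaborolan-2-yl)-4H-chromene-5-carboxylate
Conditions: B2pin2, PdCl2(dppf) (cat.), KOAc, 1,4-dioxane, 90 °C
Reagents that add atoms: bis(pinacolato)diboron, CC1(C)OB(OC1(C)C)B1OC(C)(C)C(C)(C)O1
Why: Miyaura borylation of an aryl iodide runs with the weak base KOAc, which the chromone and the ester should tolerate.

Step 8
Reactants: 10 methyl 7-methyl-4-oxo-8-(4,4,5,5-tetramethyl-1,3,2-dioxaborolan-2-yl)-4H-chromene-5-carboxylate; 11 4-bromofuran-2(5H)-one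
Product: 12 methyl 7-methyl-4-oxo-8-(5-oxo-2,5-dihydrofuran-3-yl)-4H-chromene-5-carboxylate
Conditions: Pd(OAc)2 (cat.), SPhos, K3PO4, THF–H2O, 50 °C
Reagents that add atoms: none
Why: Suzuki–Miyaura coupling of arylboronates with this vinylogous acyl bromide is a standard route to 4-aryl butenolides, and the bulky electron-rich phosphine should help the doubly ortho-substituted boronate to transmetalate.

Step 9
Reactants: 13 5-methylbenzene-1,3-diol
Product: 14 2-iodo-5-methylbenzene-1,3-diol
Conditions: I2, NaHCO3, H2O, 0 °C → rt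
Reagents that add atoms: iodine, II
Why: Iodination of resorcinols under bicarbonate conditions goes to the doubly activated position between the two hydroxyl groups, as is known for resorcinol itself.

Step 10
Reactants: 14 2-iodo-5-methylbenzene-1,3-diol
Product: 15 3-hydroxy-2-iodo-5-methylphenyl trifluoromethanesulfonate
Conditions: Tf2O (1.0 equiv), i-Pr2NEt, CH2Cl2, −78 °C
Reagents that add atoms: trifluoromethanesulfonic anhydride, O=S(=O)(OS(=O)(=O)C(F)(F)F)C(F)(F)F
Why: Mono-O-triflation of a symmetric diol with one equivalent of anhydride at low temperature should give mainly the mono-triflate, which is separable from diol and bis-triflate, and places the leaving group next to the iodine as an aryne precursor needs.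

Step 11
Reactants: 15 3-hydroxy-2-iodo-5-methylphenyl trifluoromethanesulfonate; 12 methyl 7-methyl-4-oxo-8-(5-oxo-2,5-dihydrofuran-3-yl)-4H-chromene-5-carboxylate
Product: 17 methyl 8-[5-({[2-iodo-5-methyl-3-(trifluoromethanesulfonyloxy)phenoxy]di(propan-2-yl)silyl}oxy)furan-3-yl]-7-methyl-4-oxo-4H-chromene-5-carboxylate, via aryloxysilyl triflate 16 (not isolated)
Conditions: iPr2Si(OTf)2, 2,6-lutidine, CH2Cl2, −78 °C; then 12, Et3N, −78 → 0 °C; non-aqueous work-up, used crude
Reagents that add atoms: di(propan-2-yl)silanediyl bis(trifluoromethanesulfonate), CC(C)[Si](OS(=O)(=O)C(F)(F)F)(OS(=O)(=O)C(F)(F)F)C(C)C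
Why: The hindered phenol should displace only one triflate from silicon, and the remaining silyl triflate then silylates the lactone carbonyl while Et3N removes the γ-proton (soft enolisation, the usual way to 2-silyloxyfurans), giving the aromatic furan as a mixed silaketal.

Step 12
Reactants: 17 methyl 8-[5-({[2-iodo-5-methyl-3-(trifluoromethanesulfonyloxy)phenoxy]di(propan-2-yl)silyl}oxy)furan-3-yl]-7-methyl-4-oxo-4H-chromene-5-carboxylate
Product: 22 methyl 8-(5-hydroxy-7-methyl-1,4-dioxo-1,4-dihydronaphthalen-2-yl)-7-methyl-4-oxo-4H-chromene-5-carboxylate, via arylmagnesium chloride 18 (not isolated), via aryne 19 (not isolated), via silicon-bridged cycloadduct 20 (not isolated), via naphthalene-1,4,5-triol 21 (not isolated)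
Conditions: Me3SiCH2MgCl, THF (high dilution), −78 °C → rt; then HF·pyridine, 0 °C; then air, rt
Reagents that add atoms: none
Why: Iodine–magnesium exchange at the iodide flanked by the triflate and the silyl ether, followed by loss of magnesium chloride triflate, gives 3-silyloxy-5-methylbenzyne 19, whose strained in-plane π bond is trapped by the tethered electron-rich 2-silyloxyfuran in an intramolecular Diels–Alder reaction that forms the C1–C8a and C4–C4a bonds of the later quinone at once. The closest known reaction types are intramolecular benzyne–furan cycloadditions through three-atom or disposable silicon tethers and intermolecular cycloadditions of 3-alkoxybenzynes with 2-alkoxy- or 2-silyloxyfurans. The six-membered carbocycle (ring B, the later quinone ring) closes by a concerted, probably asynchronous [4+2] cycloaddition, and the temporary six-membered 1,3-dioxa-2-silinane ring of the tether closes with it. The two bridgehead stereocentres of 20 are cis by necessity of the oxygen bridge, form as a racemate and are erased in the same flask, so no stereocontrol is needed. The selectivity required is regiochemical (the silyloxy-bearing furan carbon must join the aryne carbon next to the aryl oxygen); the O–Si–O tether enforces it and the innate polarisation reinforces it, since the unsubstituted nucleophilic furan α-carbon attacks the aryne carbon remote from oxygen, while high dilution suppresses intermolecular trapping. HF·pyridine then cleaves both Si–O bonds, the bridgehead hemiketal collapses and tautomerises to triol 21, and air should oxidise this juglone-type hydroquinone to quinone 22.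

Step 13
Reactants: 22 methyl 8-(5-hydroxy-7-methyl-1,4-dioxo-1,4-dihydronaphthalen-2-yl)-7-methyl-4-oxo-4H-chromene-5-carboxylate
Product: 23 8-(5-hydroxy-7-methyl-1,4-dioxo-1,4-dihydronaphthalen-2-yl)-7-methyl-4-oxo-4H-chromene-5-carboxylic acid
Conditions: aq. H2SO4, AcOH, 100 °C
Reagents that add atoms: water, O
Why: Acid-catalysed ester hydrolysis avoids the hydroxide and amine nucleophiles that open chromones and degrade juglones, and the non-nucleophilic counter-ion should leave the quinone untouched.

## Compound list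

1 | 1,3-dimethoxy-5-methylbenzene (3,5-dimethoxytoluene) | COc1cc(C)cc(OC)c1 | starting material
2 | (2,6-dimethoxy-4-methylphenyl)lithium | [Li]c1c(OC)cc(C)cc1OC | intermediate
3 | 1-(2,6-dimethoxy-4-methylphenyl)ethan-1-one | CC(=O)c1c(OC)cc(C)cc1OC | intermediate
4 | 1-(2,6-dihydroxy-4-methylphenyl)ethan-1-one | CC(=O)c1c(O)cc(C)cc1O | intermediate
5 | 2-acetyl-3-hydroxy-5-methylphenyl trifluoromethanesulfonate | CC(=O)c1c(O)cc(C)cc1OS(=O)(=O)C(F)(F)F | intermediate
6 | methyl 2-acetyl-3-hydroxy-5-methylbenzoate | COC(=O)c1cc(C)cc(O)c1C(C)=O | intermediate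
7 | methyl 2-acetyl-3-hydroxy-4-iodo-5-methylbenzoate | COC(=O)c1cc(C)c(I)c(O)c1C(C)=O | intermediate
8 | methyl 2-[(2E)-3-(dimethylamino)prop-2-enoyl]-3-hydroxy-4-iodo-5-methylbenzoate (enaminone) | COC(=O)c1cc(C)c(I)c(O)c1C(=O)/C=C/N(C)C | intermediate
9 | methyl 8-iodo-7-methyl-4-oxo-4H-chromene-5-carboxylate | COC(=O)c1cc(C)c(I)c2occc(=O)c12 | intermediate
10 | methyl 7-methyl-4-oxo-8-(4,4,5,5-tetramethyl-1,3,2-dioxaborolan-2-yl)-4H-chromene-5-carboxylate | COC(=O)c1cc(C)c(B3OC(C)(C)C(C)(C)O3)c2occc(=O)c12 | intermediate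
11 | 4-bromofuran-2(5H)-one | O=C1C=C(Br)CO1 | starting material
12 | methyl 7-methyl-4-oxo-8-(5-oxo-2,5-dihydrofuran-3-yl)-4H-chromene-5-carboxylate | COC(=O)c1cc(C)c(C3=CC(=O)OC3)c2occc(=O)c12 | intermediate
13 | 5-methylbenzene-1,3-diol (orcinol) | Cc1cc(O)cc(O)c1 | starting material
14 | 2-iodo-5-methylbenzene-1,3-diol | Cc1cc(O)c(I)c(O)c1 | intermediate
15 | 3-hydroxy-2-iodo-5-methylphenyl trifluoromethanesulfonate | Cc1cc(O)c(I)c(OS(=O)(=O)C(F)(F)F)c1 | intermediate
16 | [2-iodo-5-methyl-3-(trifluoromethanesulfonyloxy)phenoxy]di(propan-2-yl)silyl trifluoromethanesulfonate (aryloxysilyl triflate) | Cc1cc(O[Si](C(C)C)(C(C)C)OS(=O)(=O)C(F)(F)F)c(I)c(OS(=O)(=O)C(F)(F)F)c1 | intermediate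
17 | methyl 8-[5-({[2-iodo-5-methyl-3-(trifluoromethanesulfonyloxy)phenoxy]di(propan-2-yl)silyl}oxy)furan-3-yl]-7-methyl-4-oxo-4H-chromene-5-carboxylate | COC(=O)c1cc(C)c(-c3coc(O[Si](C(C)C)(C(C)C)Oc4cc(C)cc(OS(=O)(=O)C(F)(F)F)c4I)c3)c2occc(=O)c12 | intermediate
18 | arylmagnesium chloride (17 with MgCl in place of iodine) | COC(=O)c1cc(C)c(-c3coc(O[Si](C(C)C)(C(C)C)Oc4cc(C)cc(OS(=O)(=O)C(F)(F)F)c4[Mg]Cl)c3)c2occc(=O)c12 | intermediate
19 | aryne (3-silyloxy-5-methylbenzyne tethered through O–Si(iPr)2–O to the chromonyl furan) | COC(=O)c1cc(C)c(-c3coc(O[Si](C(C)C)(C(C)C)OC4=CC(C)=CC#C4)c3)c2occc(=O)c12 | intermediate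
20 | silicon-bridged cycloadduct: 1,4-dihydro-1,4-epoxynaphthalene with the C4 bridgehead oxygen and the C5 aryl oxygen joined by Si(iPr)2, chromonyl on C2, methyl on C7 (racemic, one enantiomer drawn, oxygen bridge cis) | CC(C)[Si]1(C(C)C)Oc2cc(C)cc3c2[C@]2(O1)C=C(c4c(C)cc(C(=O)OC)c5c(=O)ccoc45)[C@H]3O2 | intermediate
21 | methyl 7-methyl-4-oxo-8-(1,4,5-trihydroxy-7-methylnaphthalen-2-yl)-4H-chromene-5-carboxylate | COC(=O)c1cc(C)c(-c3cc(O)c4c(O)cc(C)cc4c3O)c2occc(=O)c12 | intermediate
22 | methyl 8-(5-hydroxy-7-methyl-1,4-dioxo-1,4-dihydronaphthalen-2-yl)-7-methyl-4-oxo-4H-chromene-5-carboxylate | Cc1cc(O)c2c(c1)C(=O)C(c1c(C)cc(C(=O)OC)c3c(=O)ccoc13)=CC2=O | intermediate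
23 | 8-(5-hydroxy-7-methyl-1,4-dioxo-1,4-dihydronaphthalen-2-yl)-7-methyl-4-oxo-4H-chromene-5-carboxylic acid | Cc1cc(O)c2c(c1)C(=O)C(c1c(C)cc(C(=O)O)c3c(=O)ccoc13)=CC2=O | target

## Step count and risks

Total step count: 13. Longest linear sequence: 11 steps (steps 1–8, then 11–13); the aryne branch (steps 9–10) joins at step 11.

Steps most likely to fail:

1. Step 12. The short O–Si–O tether may not let the furan reach the in-plane aryne π bond, so the aryne could be lost to oligomerisation or to [2+2] addition across the silyl enol ether; the Grignard reagent could also add to the chromone before the exchange. The fallback gives up the tether and sets out from 15 and 12. Phenol 15 is silylated (TBSCl, imidazole, DMF) to 3-[(tert-butyldimethylsilyl)oxy]-2-iodo-5-methylphenyl trifluoromethanesulfonate F1, and butenolide 12 is converted (TIPSOTf, Et3N, CH2Cl2) into methyl 7-methyl-4-oxo-8-{5-[tri(propan-2-yl)silyloxy]furan-3-yl}-4H-chromene-5-carboxylate F2. Me3SiCH2MgCl acting on F1 in the presence of F2 should release 3-[(tert-butyldimethylsilyl)oxy]-5-methylbenzyne F3, which is trapped intermolecularly. The regiochemistry then rests only on the polarisation of the 3-silyloxyaryne and should give the oxygen-bridged bis-silyl cycloadduct F4. TBAF/AcOH and air then lead through triol 21 to quinone 22, where the route is rejoined.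

2. Step 11. The unsymmetrical silaketal may not assemble cleanly: silicon may take up two aryloxy groups, the Lewis-basic chromone carbonyl may sequester the silyl triflate, or the silyl dienol ether of the elaborate butenolide may hydrolyse during isolation. The fallback changes the order of fragment union and sets out from 15, 11 and 10. The tether is built on the small bromobutenolide 11 (iPr2Si(OTf)2, 2,6-lutidine; then 11, Et3N) to give 3-({[(4-bromofuran-2-yl)oxy]di(propan-2-yl)silyl}oxy)-2-iodo-5-methylphenyl trifluoromethanesulfonate F5. The sequence of step 12 (selective iodine–magnesium exchange, cycloaddition, HF·pyridine, air) should then pass through the tethered aryne [(4-bromofuran-2-yl)oxy][(5-methylcyclohexa-1,5-dien-3-yn-1-yl)oxy]di(propan-2-yl)silane F6, the silicon-bridged bromo cycloadduct F7 and 2-bromo-7-methylnaphthalene-1,4,5-triol F8 to 2-bromo-5-hydroxy-7-methylnaphthalene-1,4-dione F9. Suzuki–Miyaura coupling of F9 with boronate 10 (PdCl2(dppf), CsF, 1,4-dioxane) then gives 22, where the route is rejoined.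

3. Step 5. Iodination may go to the position para to the hydroxyl (between CH3 and CO2CH3) or twice, which after step 6 would give the 6-iodochromone series. The fallback moves the halogenation to the symmetric diol and sets out from 4. NIS (1 equiv) can give only 1-(2,6-dihydroxy-3-iodo-4-methylphenyl)ethan-1-one F10. Site-selective triflation of the less hindered hydroxyl, the one not flanked by iodine (PhNTf2, K2CO3), should give 2-acetyl-3-hydroxy-4-iodo-5-methylphenyl trifluoromethanesulfonate F11; this selectivity is the fallback's own uncertainty. DMF-DMA gives the enaminone 2-[(2E)-3-(dimethylamino)prop-2-enoyl]-3-hydroxy-4-iodo-5-methylphenyl trifluoromethanesulfonate F12, and acid closes it through the only free hydroxyl to 8-iodo-7-methyl-4-oxo-4H-chromen-5-yl trifluoromethanesulfonate F13. Iodine-selective Miyaura borylation gives 7-methyl-4-oxo-8-(4,4,5,5-tetramethyl-1,3,2-dioxaborolan-2-yl)-4H-chromen-5-yl trifluoromethanesulfonate F14. Suzuki–Miyaura coupling with 11 gives 7-methyl-4-oxo-8-(5-oxo-2,5-dihydrofuran-3-yl)-4H-chromen-5-yl trifluoromethanesulfonate F15. Methoxycarbonylation of the triflate (Pd(OAc)2, dppp, CO, MeOH, Et3N) then gives 12, where the route is rejoined.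

## Further compounds

F1 | step 12 | 3-[(tert-butyldimethylsilyl)oxy]-2-iodo-5-methylphenyl trifluoromethanesulfonate | Cc1cc(O[Si](C)(C)C(C)(C)C)c(I)c(OS(=O)(=O)C(F)(F)F)c1
F2 | step 12 | methyl 7-methyl-4-oxo-8-{5-[tri(propan-2-yl)silyloxy]furan-3-yl}-4H-chromene-5-carboxylate | COC(=O)c1cc(C)c(-c3coc(O[Si](C(C)C)(C(C)C)C(C)C)c3)c2occc(=O)c12
F3 | step 12 | 3-[(tert-butyldimethylsilyl)oxy]-5-methylbenzyne | C[Si](C)(OC1=CC(C)=CC#C1)C(C)(C)C
F4 | step 12 | oxygen-bridged bis-silyl cycloadduct: 1,4-dihydro-1,4-epoxynaphthalene with OTIPS on bridgehead C4, OTBS on C5, chromonyl on C2, methyl on C7 (racemic, one enantiomer drawn) | CC(C)[Si](O[C@@]12C=C(c3c(C)cc(C(=O)OC)c4c(=O)ccoc34)[C@@H](O1)c1cc(C)cc(O[Si](C)(C)C(C)(C)C)c12)(C(C)C)C(C)C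
F5 | step 11 | 3-({[(4-bromofuran-2-yl)oxy]di(propan-2-yl)silyl}oxy)-2-iodo-5-methylphenyl trifluoromethanesulfonate | Cc1cc(O[Si](C(C)C)(C(C)C)Oc2cc(Br)co2)c(I)c(OS(=O)(=O)C(F)(F)F)c1
F6 | step 11 | [(4-bromofuran-2-yl)oxy][(5-methylcyclohexa-1,5-dien-3-yn-1-yl)oxy]di(propan-2-yl)silane (tethered aryne) | CC(C)[Si](Oc1cc(Br)co1)(OC1=CC(C)=CC#C1)C(C)C
F7 | step 11 | silicon-bridged bromo cycloadduct: 2-bromo-1,4-dihydro-1,4-epoxynaphthalene with the C4 bridgehead oxygen and the C5 oxygen joined by Si(iPr)2, methyl on C7 (racemic, one enantiomer drawn) | CC(C)[Si]1(C(C)C)Oc2cc(C)cc3c2[C@]2(O1)C=C(Br)[C@H]3O2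
F8 | step 11 | 2-bromo-7-methylnaphthalene-1,4,5-triol | Cc1cc(O)c2c(O)cc(Br)c(O)c2c1
F9 | step 11 | 2-bromo-5-hydroxy-7-methylnaphthalene-1,4-dione | Cc1cc(O)c2c(c1)C(=O)C(Br)=CC2=O
F10 | step 5 | 1-(2,6-dihydroxy-3-iodo-4-methylphenyl)ethan-1-one | CC(=O)c1c(O)cc(C)c(I)c1O
F11 | step 5 | 2-acetyl-3-hydroxy-4-iodo-5-methylphenyl trifluoromethanesulfonate | CC(=O)c1c(O)c(I)c(C)cc1OS(=O)(=O)C(F)(F)F
F12 | step 5 | 2-[(2E)-3-(dimethylamino)prop-2-enoyl]-3-hydroxy-4-iodo-5-methylphenyl trifluoromethanesulfonate | CN(C)/C=C/C(=O)c1c(O)c(I)c(C)cc1OS(=O)(=O)C(F)(F)F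
F13 | step 5 | 8-iodo-7-methyl-4-oxo-4H-chromen-5-yl trifluoromethanesulfonate | Cc1cc(OS(=O)(=O)C(F)(F)F)c2c(=O)ccoc2c1I
F14 | step 5 | 7-methyl-4-oxo-8-(4,4,5,5-tetramethyl-1,3,2-dioxaborolan-2-yl)-4H-chromen-5-yl trifluoromethanesulfonate | Cc1cc(OS(=O)(=O)C(F)(F)F)c2c(=O)ccoc2c1B1OC(C)(C)C(C)(C)O1
F15 | step 5 | 7-methyl-4-oxo-8-(5-oxo-2,5-dihydrofuran-3-yl)-4H-chromen-5-yl trifluoromethanesulfonate | Cc1cc(OS(=O)(=O)C(F)(F)F)c2c(=O)ccoc2c1C1=CC(=O)OC1
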